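**Retrosynthetic overview**

1. The target comes from its C2'-bromo, O-silyl precursor: the C2' hydroxyl is made from C–Br by lithiation, borylation and oxidation, and the primary alcohol is freed by desilylation.
2. Ring B is not coupled to ring A as an arene. It is built on the ring-A oxygen: C2', C3', C4' and C5' are C3, C4, C5 and C6 of a 3-bromo-4-methoxy-6-alkyl-2-pyrone, and C1' and C6' are the two sp carbons of the ethynyl ether of ring A. A [4+2] addition forms C1'–C2' and C5'–C6', and the lactone bridge leaves as CO2.
3. The feature on which this rests is the run of oxygenated carbons in ring B, C1' (O-aryl), C2' (OH) and C3' (OMe), with the chain on C5'. This pattern matches the substituents and polarity of a 3-halo-4-alkoxy-6-alkyl-2-pyrone combined with a terminal ynol ether.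
4. The pyrone comes from 4-methoxy-6-methyl-2-pyrone by side-chain alkylation and C3 bromination. The ynol ether comes from 4-allyl-2,6-dimethoxyphenol by hydrogenation, dichlorovinylation with trichloroethylene and elimination.
5. Ring order: ring A is bought; ring B is the only ring formed, in the benzannulation.

Key step: step 6

Remark on the chemistry: the target has no stereocentre. 4-Methoxy-6-methyl-2H-pyran-2-one and tert-butyl(2-iodoethoxy)dimethylsilane are assumed to be purchasable; the iodide is chosen because β-silyloxy bromides alkylate sluggishly.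

**Route**

Step 1
Reactants: 1 4-methoxy-6-methyl-2H-pyran-2-one; 2 tert-butyl(2-iodoethoxy)dimethylsilane
Product: 4 6-[3-(tert-butyldimethylsilyloxy)propyl]-4-methoxy-2H-pyran-2-one, via lithium dienolate 3 (not isolated)
Conditions: LiN(i-Pr)2 (1.1 equiv), THF, −78 °C; then 2, DMPU, −78 → −20 °C
Reagents that add atoms: none
Why: Deprotonation of the vinylogous C6-methyl group gives a delocalised lithium dienolate that should be C-alkylated at the exocyclic carbon by the primary iodide in an SN2 reaction (lateral enolate alkylation of a 6-methyl-2-pyrone).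

Step 2
Reactants: 4 6-[3-(tert-butyldimethylsilyloxy)propyl]-4-methoxy-2H-pyran-2-one
Product: 5 3-bromo-6-[3-(tert-butyldimethylsilyloxy)propyl]-4-methoxy-2H-pyran-2-one
Conditions: NBS (1.05 equiv), MeCN, 0 °C → rt, dark
Reagents that add atoms: N-bromosuccinimide, O=C1CCC(=O)N1Br
Why: Electrophilic bromination of the vinylogous ester should occur at C3, the most nucleophilic ring carbon between the lactone carbonyl and the 4-methoxy group, and the neutral, dark conditions spare the silyl ether and the side-chain CH2 groups.

Step 3
Reactants: 6 4-allyl-2,6-dimethoxyphenol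
Product: 7 2,6-dimethoxy-4-propylphenol
Conditions: H2 (1 atm), 10% Pd/C, EtOAc, rt
Reagents that add atoms: none
Why: Heterogeneous catalytic hydrogenation saturates the terminal alkene and leaves the arene, the methyl ethers and the phenol untouched.

Step 4
Reactants: 7 2,6-dimethoxy-4-propylphenol; 8 trichloroethylene
Product: 10 (E)-2-[(1,2-dichlorovinyl)oxy]-1,3-dimethoxy-5-propylbenzene, via dichloroacetylene 9 (not isolated)
Conditions: K2CO3 (2 equiv), DMF, 70 °C
Reagents that add atoms: none
Why: Base-induced dehydrochlorination of trichloroethylene gives dichloroacetylene, to which the phenoxide adds in anti fashion (elimination–addition synthesis of aryl 1,2-dichlorovinyl ethers), so the hindered oxygen is bonded to an unhindered sp carbon.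

Step 5
Reactants: 10 (E)-2-[(1,2-dichlorovinyl)oxy]-1,3-dimethoxy-5-propylbenzene
Product: 13 2-(ethynyloxy)-1,3-dimethoxy-5-propylbenzene, via chloroethynyl ether 11 (not isolated), via lithium acetylide 12 (not isolated)
Conditions: n-BuLi (2.5 equiv), Et2O, −78 → −40 °C; then H2O, −78 → 0 °C; used at once
Reagents that add atoms: none
Why: β-Elimination of HCl gives the chloroalkynyl ether, chlorine–lithium exchange gives the lithium acetylide and water protonates it (dichlorovinyl ether route to terminal ynol ethers); the aryl ether has no β-hydrogen for retro-ene loss.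

Step 6
Reactants: 5 3-bromo-6-[3-(tert-butyldimethylsilyloxy)propyl]-4-methoxy-2H-pyran-2-one; 13 2-(ethynyloxy)-1,3-dimethoxy-5-propylbenzene
Product: 15 tert-butyl{3-[4-bromo-3-(2,6-dimethoxy-4-propylphenoxy)-5-methoxyphenyl]propoxy}dimethylsilane, via bicyclic lactone 14 (not isolated)
Conditions: 13 (3 equiv, in portions), BHT (cat.), o-xylene (about 1 M), sealed tube, Ar, 150 °C
Reagents that add atoms: none
Why: Proposed new method: pyrone 5 should serve as the 4π partner, its C6 being the electrophilic δ-terminus of the unsaturated lactone (lowered further by the C3 bromine), and ynol ether 13 as the 2π partner with its largest HOMO coefficient on the terminal CH, so a concerted but asynchronous inverse-demand [4+2] addition is expected in which C6–CH bonding runs ahead of C3–C(OAr) bonding. The closest known reaction types are the pyrone–alkyne benzannulation with loss of CO2 and the cycloadditions of 3-bromo-2-pyrones and 3-acyl-2-pyrones with enol ethers, ketene acetals and ynamines, all of which place the heteroatom-bearing carbon next to pyrone C3; a 4-alkoxy-3-bromo-2-pyrone has not been paired with an aryl ynol ether, hence the label. Ring B is closed by this intermolecular [4+2] cycloaddition across pyrone C3 and C6 (bonds C1'–C2' and C5'–C6'), giving the 2-oxabicyclo[2.2.2]octadienone 14, whose lactone bridge should leave as CO2 by retro-[4+2] at the reaction temperature, so the arene forms without an oxidant. No stereocentre remains, because the two bridgehead centres of racemic 14 become sp2 carbons. The step needs regioselectivity (the O-aryl carbon must bond to the brominated C3), which the matched polarity of the partners should secure, and both pyrone termini are fully substituted, so sterics do not oppose it. It also needs the cycloaddition to outrun oligomerisation of the ynol ether, which the excess of 13, the absence of a retro-ene pathway and the radical inhibitor should favour; the 4-methoxy group makes the pyrone less electron-poor, and this is the main risk.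

Step 7
Reactants: 15 tert-butyl{3-[4-bromo-3-(2,6-dimethoxy-4-propylphenoxy)-5-methoxyphenyl]propoxy}dimethylsilane
Product: 18 4-[3-(tert-butyldimethylsilyloxy)propyl]-2-(2,6-dimethoxy-4-propylphenoxy)-6-methoxyphenol, via aryllithium 16 (not isolated), via lithium aryltrimethoxyborate 17 (not isolated)
Conditions: n-BuLi (1.1 equiv), THF, −78 °C; B(OMe)3 (2 equiv), −78 → 0 °C; 30% aq H2O2, 0 °C → rt
Reagents that add atoms: hydrogen peroxide, OO
Why: Bromine–lithium exchange at −78 °C gives an aryllithium flanked by two ether oxygens, B(OMe)3 captures it as the ate complex, and peroxide oxidises the C–B bond by 1,2-aryl migration to oxygen (lithiation–borylation–oxidation), so the hydroxyl appears exactly at C2'.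

Step 8
Reactants: 18 4-[3-(tert-butyldimethylsilyloxy)propyl]-2-(2,6-dimethoxy-4-propylphenoxy)-6-methoxyphenol
Product: 19 2-(2,6-dimethoxy-4-propylphenoxy)-4-(3-hydroxypropyl)-6-methoxyphenol (CNP0368877.0)
Conditions: Bu4NF (2.2 equiv), THF, 0 °C → rt
Reagents that add atoms: none
Why: Fluoride-mediated desilylation, driven by Si–F bond formation, frees the primary alcohol; the diaryl ether, the methyl ethers and the phenol are inert to it.

**Compound list**

1 | 4-methoxy-6-methyl-2H-pyran-2-one | Cc1cc(OC)cc(=O)o1 | starting material
2 | tert-butyl(2-iodoethoxy)dimethylsilane | ICCO[Si](C)(C)C(C)(C)C | starting material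
3 | 6-(lithiomethyl)-4-methoxy-2H-pyran-2-one, the lithium dienolate of 1 (formed in the flask, not isolated) | [Li]Cc1cc(OC)cc(=O)o1 | intermediate
4 | 6-[3-(tert-butyldimethylsilyloxy)propyl]-4-methoxy-2H-pyran-2-one | O=c1cc(OC)cc(CCCO[Si](C)(C)C(C)(C)C)o1 | intermediate
5 | 3-bromo-6-[3-(tert-butyldimethylsilyloxy)propyl]-4-methoxy-2H-pyran-2-one | O=c1oc(CCCO[Si](C)(C)C(C)(C)C)cc(OC)c1Br | intermediate
6 | 4-allyl-2,6-dimethoxyphenol | C=CCc1cc(OC)c(O)c(OC)c1 | starting material
7 | 2,6-dimethoxy-4-propylphenol | CCCc1cc(OC)c(O)c(OC)c1 | intermediate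
8 | trichloroethylene | ClC=C(Cl)Cl | starting material
9 | dichloroacetylene (formed in the flask, not isolated) | ClC#CCl | intermediate
10 | (E)-2-[(1,2-dichlorovinyl)oxy]-1,3-dimethoxy-5-propylbenzene | Cl/C=C(/Cl)Oc1c(OC)cc(CCC)cc1OC | intermediate
11 | 2-[(chloroethynyl)oxy]-1,3-dimethoxy-5-propylbenzene (formed in the flask, not isolated) | ClC#COc1c(OC)cc(CCC)cc1OC | intermediate
12 | [(2,6-dimethoxy-4-propylphenoxy)ethynyl]lithium (formed in the flask, not isolated) | [Li]C#COc1c(OC)cc(CCC)cc1OC | intermediate
13 | 2-(ethynyloxy)-1,3-dimethoxy-5-propylbenzene | C#COc1c(OC)cc(CCC)cc1OC | intermediate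
14 | 4-bromo-1-[3-(tert-butyldimethylsilyloxy)propyl]-8-(2,6-dimethoxy-4-propylphenoxy)-5-methoxy-2-oxabicyclo[2.2.2]octa-5,7-dien-3-one (racemic, one enantiomer drawn; formed in the flask, not isolated) | O=C1O[C@]2(CCCO[Si](C)(C)C(C)(C)C)C=C(OC)[C@@]1(Br)C(Oc1c(OC)cc(CCC)cc1OC)=C2 | intermediate
15 | tert-butyl{3-[4-bromo-3-(2,6-dimethoxy-4-propylphenoxy)-5-methoxyphenyl]propoxy}dimethylsilane | CCCc1cc(OC)c(Oc2cc(CCCO[Si](C)(C)C(C)(C)C)cc(OC)c2Br)c(OC)c1 | intermediate
16 | {4-[3-(tert-butyldimethylsilyloxy)propyl]-2-(2,6-dimethoxy-4-propylphenoxy)-6-methoxyphenyl}lithium (formed in the flask, not isolated) | CCCc1cc(OC)c(Oc2cc(CCCO[Si](C)(C)C(C)(C)C)cc(OC)c2[Li])c(OC)c1 | intermediate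
17 | lithium {4-[3-(tert-butyldimethylsilyloxy)propyl]-2-(2,6-dimethoxy-4-propylphenoxy)-6-methoxyphenyl}trimethoxyborate (formed in the flask, not isolated) | [Li+].CCCc1cc(OC)c(Oc2cc(CCCO[Si](C)(C)C(C)(C)C)cc(OC)c2[B-](OC)(OC)OC)c(OC)c1 | intermediate
18 | 4-[3-(tert-butyldimethylsilyloxy)propyl]-2-(2,6-dimethoxy-4-propylphenoxy)-6-methoxyphenol | CCCc1cc(OC)c(Oc2cc(CCCO[Si](C)(C)C(C)(C)C)cc(OC)c2O)c(OC)c1 | intermediate
19 | 2-(2,6-dimethoxy-4-propylphenoxy)-4-(3-hydroxypropyl)-6-methoxyphenol | CCCc1cc(OC)c(Oc2cc(CCCO)cc(OC)c2O)c(OC)c1 | target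

**Step count and risks**

Total step count: 8. Longest linear sequence: 6 steps (steps 3, 4, 5, 6, 7, 8, from 6 to 19).

Steps most likely to fail:

1. Step 6 (proposed new method). The 4-methoxy group reduces the electron deficiency of the pyrone, so the cycloaddition may be slower than thermal oligomerisation or adventitious hydration of the ynol ether, and ring B would then not form. The fallback uses known chemistry and closes the diaryl ether by copper-catalysed arylation of the phenol instead. It sets out from phenol 7 and returns to the route at target 19. Commercial 5-bromovanillin is benzylated (BnBr, K2CO3, DMF) to 4-(benzyloxy)-3-bromo-5-methoxybenzaldehyde F1. Ullmann-type coupling of 7 with F1 (CuI, picolinic acid, K3PO4, DMSO, 90–100 °C) should give 4-(benzyloxy)-3-(2,6-dimethoxy-4-propylphenoxy)-5-methoxybenzaldehyde F2. Wittig olefination with Ph3P=CHCO2Et in toluene should give ethyl (E)-3-[4-(benzyloxy)-3-(2,6-dimethoxy-4-propylphenoxy)-5-methoxyphenyl]prop-2-enoate F3. Hydrogenation (H2, 10% Pd/C, EtOAc) saturates the alkene and removes the benzyl group to give ethyl 3-[3-(2,6-dimethoxy-4-propylphenoxy)-4-hydroxy-5-methoxyphenyl]propanoate F4. Reduction with LiAlH4 in THF at 0 °C then gives 19.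

2. Step 1. SN2 displacement at the β-silyloxy iodide may be slow, so that E2 elimination to the silyl vinyl ether with proton return to 1, or a second alkylation of the product, competes. The fallback sets out from pyrone 1 (through dienolate 3) and returns at 4. It replaces the iodide with the much more electrophilic cyclic sulfate 1,3,2-dioxathiolane 2,2-dioxide (THF, −78 → 0 °C), which should give lithium 3-(4-methoxy-2-oxo-2H-pyran-6-yl)propyl sulfate F5. Mild hydrolysis of the sulfate monoester (catalytic H2SO4, H2O, THF, rt) gives 6-(3-hydroxypropyl)-4-methoxy-2H-pyran-2-one F6. Silylation (TBSCl, imidazole, DMF) gives 4.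

3. Step 7. Boron capture of the doubly ortho-flanked aryllithium may be incomplete, with proton return on quench (net debromination) or butylation by 1-bromobutane, and the electron-rich phenol may be over-oxidised by peroxide. The fallback sets out from bromide 15 and returns at 18. It uses palladium-catalysed hydroxylation (Pd2(dba)3, 2-di-tert-butylphosphino-2',4',6'-triisopropylbiphenyl, KOH, 1,4-dioxane/H2O, 100 °C, then acidification), which avoids both the organolithium and the peroxide. It makes no compound outside the list (F0). Should the silyl ether be lost under these conditions, the product would be 19 directly.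

**Further compounds**

F1 | step 6 | 4-(benzyloxy)-3-bromo-5-methoxybenzaldehyde | O=Cc1cc(Br)c(OCc2ccccc2)c(OC)c1
F2 | step 6 | 4-(benzyloxy)-3-(2,6-dimethoxy-4-propylphenoxy)-5-methoxybenzaldehyde | CCCc1cc(OC)c(Oc2cc(C=O)cc(OC)c2OCc2ccccc2)c(OC)c1
F3 | step 6 | ethyl (E)-3-[4-(benzyloxy)-3-(2,6-dimethoxy-4-propylphenoxy)-5-methoxyphenyl]prop-2-enoate | CCCc1cc(OC)c(Oc2cc(/C=C/C(=O)OCC)cc(OC)c2OCc2ccccc2)c(OC)c1
F4 | step 6 | ethyl 3-[3-(2,6-dimethoxy-4-propylphenoxy)-4-hydroxy-5-methoxyphenyl]propanoate | CCCc1cc(OC)c(Oc2cc(CCC(=O)OCC)cc(OC)c2O)c(OC)c1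
F5 | step 1 | lithium 3-(4-methoxy-2-oxo-2H-pyran-6-yl)propyl sulfate | [Li+].[O-]S(=O)(=O)OCCCc1cc(OC)cc(=O)o1
F6 | step 1 | 6-(3-hydroxypropyl)-4-methoxy-2H-pyran-2-one | OCCCc1cc(OC)cc(=O)o1
F0 | step 7 | none | none
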